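**Retrosynthetic overview**
1. The α-methylene-γ-butyrolactone (ring O–C12(=O)–C11(=C13H2)–C7–C6) is the Baeyer–Villiger product of a 2-methylenecyclobutanone (ring C12–C11–C7–C6). That four-membered ring is the [2+2] adduct of a ketene C12=C6 with the C7=C11 bond of a terminal allene C7=C11=C13, and this relation is what makes the key step possible.
2. Key disconnection: an intramolecular vinylketene–allene [2+2] of a seco acid chloride forms C11–C12 and C6–C7 in one operation, closing the cyclobutanone and the ten-membered carbocycle together. The furanone is carried as a Co2(CO)6-masked ynone C1(=O)–C2≡C3 with C10–OSiEt3.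
3. Ring order: ten-membered ring plus cyclobutanone (step 15), then γ-lactone by insertion of one oxygen between C12 and C6 (step 17), then 3(2H)-furanone by 5-endo-dig closure of O10 onto C3 (step 18).
4. The seco acid comes from Sonogashira union (C3–C4) of an allenyl hydroxy ynone with a (Z)-bromoalkene. The ynone derives from (R)-citramalic acid (C10 from the chiral pool, C8 by asymmetric transfer hydrogenation, allene by Crabbé homologation, a temporary γ-lactone differentiating O8 and O10). The bromoalkene derives from bromoallylation of propargyl acetate, which fixes the C4=C5 geometry.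

Key step: step 15

Remark: locants C1–C15 are germacrane locants of the target (C1 furanone C=O, C2=C3 furanone alkene, C4=C5 ring alkene bearing C15H2OAc, C6 lactone carbinol, C7, C8 methacrylate carbinol, C9, C10 quaternary carbon, C11=C13 methylene, C12 lactone C=O); hydroxy ynone 12 is assumed to react from its open-chain form, with which any cyclic hemiketal is in equilibrium.

**Route**

Step 1
Reactants: 1 (R)-citramalic acid
Product: 2 (R)-2-(2,2,4-trimethyl-5-oxo-1,3-dioxolan-4-yl)acetic acid
Conditions: Me2C(OMe)2, TsOH·H2O (cat.), acetone, rt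
Reagents that add atoms: 2,2-dimethoxypropane COC(C)(C)OC
Why: Acid-catalysed acetonide (1,3-dioxolan-4-one) formation engages only the α-hydroxy acid, so the C8 carboxyl stays free and the chiral-pool C10 centre is untouched.

Step 2
Reactants: 2 (R)-2-(2,2,4-trimethyl-5-oxo-1,3-dioxolan-4-yl)acetic acid; 3 (trimethylsilyl)acetylene
Product: 5 (R)-2,2,5-trimethyl-5-[2-oxo-4-(trimethylsilyl)but-3-yn-1-yl]-1,3-dioxolan-4-one, via acid chloride 4 (not isolated)
Conditions: (COCl)2, DMF (cat.), CH2Cl2, 0 °C → rt; then 3, PdCl2(PPh3)2 (2 mol %), CuI (4 mol %), Et3N, THF, rt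
Reagents that add atoms: none
Why: Acyl Sonogashira coupling of the acid chloride with the terminal alkyne should give the ynone without touching the dioxolanone.

Step 3
Reactants: 5 (R)-2,2,5-trimethyl-5-[2-oxo-4-(trimethylsilyl)but-3-yn-1-yl]-1,3-dioxolan-4-one
Product: 7 (3R,5S)-3-hydroxy-3-methyl-5-[(trimethylsilyl)ethynyl]oxolan-2-one, via hydroxy dioxolanone 6 (not isolated)
Conditions: RuCl[(S,S)-TsDPEN](p-cymene) (1 mol %), KOH (1 mol %), iPrOH, rt; then TsOH·H2O (5 mol %), CH2Cl2, rt
Reagents that add atoms: none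
Why: Noyori asymmetric transfer hydrogenation of the alkynyl ketone sets C8 as S by reagent control (alkynyl versus alkyl differentiation by the (S,S) catalyst); acid then lets the new hydroxyl open the dioxolanone (translactonisation), which ties up O8 and frees the tertiary C10 hydroxyl.

Step 4
Reactants: 7 (3R,5S)-3-hydroxy-3-methyl-5-[(trimethylsilyl)ethynyl]oxolan-2-one
Product: 8 (3R,5S)-5-ethynyl-3-hydroxy-3-methyloxolan-2-one
Conditions: TBAF, AcOH, THF, 0 °C
Reagents that add atoms: none
Why: Buffered fluoride protodesilylation of the alkynylsilane should leave the lactone intact.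

Step 5
Reactants: 8 (3R,5S)-5-ethynyl-3-hydroxy-3-methyloxolan-2-one
Product: 9 (3R,5S)-3-hydroxy-3-methyl-5-(propa-1,2-dien-1-yl)oxolan-2-one
Conditions: (CH2O)n, CuI (0.5 equiv), Cy2NH, 1,4-dioxane, reflux
Reagents that add atoms: paraformaldehyde (formaldehyde unit) C=O
Why: Crabbé homologation (Mannich reaction of the copper acetylide, then 1,5-hydride shift with loss of the imine) should turn the terminal alkyne into the terminal allene without touching C8.

Step 6
Reactants: 9 (3R,5S)-3-hydroxy-3-methyl-5-(propa-1,2-dien-1-yl)oxolan-2-one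
Product: 10 (3R,5S)-3-methyl-5-(propa-1,2-dien-1-yl)-3-[(triethylsilyl)oxy]oxolan-2-one
Conditions: TESOTf, 2,6-lutidine, CH2Cl2, −78 → 0 °C
Reagents that add atoms: triethylsilyl triflate CC[Si](CC)(CC)OS(=O)(=O)C(F)(F)F
Why: Silyl triflate silylation is the standard way to protect a hindered tertiary alcohol; the ether blocks early furanone formation and acylation of O10 by the ketene later on.

Step 7
Reactants: 10 (3R,5S)-3-methyl-5-(propa-1,2-dien-1-yl)-3-[(triethylsilyl)oxy]oxolan-2-one; 11 ethynylmagnesium bromide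
Product: 12 (4R,6S)-6-hydroxy-4-methyl-4-[(triethylsilyl)oxy]nona-7,8-dien-1-yn-3-one
Conditions: THF, −78 → −30 °C; aq. NH4Cl
Reagents that add atoms: none
Why: Mono-addition of the alkynyl Grignard reagent to the lactone should stop at the magnesium hemiketal, which opens on work-up to the ynone (C1–C3) and releases the C8 hydroxyl.

Step 8
Reactants: 13 prop-2-yn-1-yl acetate; 14 allyl bromide
Product: 15 (Z)-2-bromohexa-2,5-dien-1-yl acetate
Conditions: PdBr2(PhCN)2 (2 mol %), 14 (neat, excess), rt
Reagents that add atoms: none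
Why: Palladium-catalysed bromoallylation of a terminal alkyne (syn-bromopalladation with Br at the internal carbon, insertion of allyl bromide, β-bromide elimination) places Br and the new CH2 cis, which fixes the C4=C5 geometry of the target.

Step 9
Reactants: 15 (Z)-2-bromohexa-2,5-dien-1-yl acetate
Product: 16 (Z)-5-acetoxy-4-bromopent-3-enoic acid
Conditions: RuCl3·xH2O (2 mol %), NaIO4, MeCN/EtOAc/H2O, 0 °C → rt
Reagents that add atoms: sodium periodate [Na+].[O-]I(=O)(=O)=O
Why: Ruthenium tetroxide cleavage of the monosubstituted terminal alkene should give the acid, the electron-poor bromoalkene reacting more slowly.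

Step 10
Reactants: 16 (Z)-5-acetoxy-4-bromopent-3-enoic acid
Product: 17 tert-butyl (Z)-5-acetoxy-4-bromopent-3-enoate
Conditions: tBuOC(=NH)CCl3, BF3·OEt2 (cat.), CH2Cl2/cyclohexane, rt
Reagents that add atoms: tert-butyl 2,2,2-trichloroacetimidate CC(C)(C)OC(=N)C(Cl)(Cl)Cl
Why: Acid-catalysed imidate tert-butylation esterifies without base, so the β,γ-alkene should not move into conjugation.

Step 11
Reactants: 12 (4R,6S)-6-hydroxy-4-methyl-4-[(triethylsilyl)oxy]nona-7,8-dien-1-yn-3-one; 17 tert-butyl (Z)-5-acetoxy-4-bromopent-3-enoate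
Product: 18 tert-butyl (3E,8R,10S)-4-(acetoxymethyl)-10-hydroxy-8-methyl-7-oxo-8-[(triethylsilyl)oxy]trideca-3,11,12-trien-5-ynoate
Conditions: Pd(PPh3)4 (5 mol %), CuI (10 mol %), iPr2NEt, THF, rt → 40 °C
Reagents that add atoms: none
Why: Sonogashira coupling with retention of alkene geometry joins C3 to C4 (alkyne cis to the CH2CO2tBu arm); the hindered amine limits conjugate addition to the ynone, and the still free C8 hydroxyl avoids an ionisable allenyl ester under palladium catalysis.

Step 12
Reactants: 18 tert-butyl (3E,8R,10S)-4-(acetoxymethyl)-10-hydroxy-8-methyl-7-oxo-8-[(triethylsilyl)oxy]trideca-3,11,12-trien-5-ynoate; 19 methacrylic anhydride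
Product: 20 tert-butyl (3E,8R,10S)-4-(acetoxymethyl)-8-methyl-10-(methacryloyloxy)-7-oxo-8-[(triethylsilyl)oxy]trideca-3,11,12-trien-5-ynoate
Conditions: Et3N, DMAP (10 mol %), CH2Cl2, 0 °C
Reagents that add atoms: none
Why: DMAP-catalysed acylation of the only free (secondary) hydroxyl installs the C8 ester of the target.

Step 13
Reactants: 20 tert-butyl (3E,8R,10S)-4-(acetoxymethyl)-8-methyl-10-(methacryloyloxy)-7-oxo-8-[(triethylsilyl)oxy]trideca-3,11,12-trien-5-ynoate
Product: 21 hexacarbonyldicobalt complex of ester 20 (Co2(CO)6 bridging the C2≡C3 alkyne)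
Conditions: Co2(CO)8 (1.05 equiv), CH2Cl2, rt
Reagents that add atoms: octacarbonyldicobalt O=C=[Co](=C=O)(=C=O)(=C=O)[Co](=C=O)(=C=O)(=C=O)=C=O
Why: Alkyne complexation by Co2(CO)8 is selective for the triple bond over the allene and alkenes; it bends the ynone to about 140° and removes it from conjugation.

Step 14
Reactants: 21 hexacarbonyldicobalt complex of ester 20
Product: 23 hexacarbonyldicobalt complex of the seco acid (free CO2H in place of the tert-butyl ester of 21), via trimethylsilyl ester 22 (not isolated)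
Conditions: TMSOTf, 2,6-lutidine, CH2Cl2, 0 °C; then pH 7 buffer
Reagents that add atoms: none
Why: Silyl triflate-mediated tert-butyl ester cleavage (loss of isobutene) and hydrolysis of the silyl ester should give the acid; the buffered conditions spare the TES ether and the cluster, and the complexed alkyne cannot be attacked by the carboxyl group.

Step 15
Reactants: 23 hexacarbonyldicobalt complex of the seco acid
Product: 26 hexacarbonyldicobalt complex of cyclobutanone 27 (2-methylenecyclobutanone trans-fused at C6–C7 to the ten-membered ring), via acid chloride 24 (not isolated), via vinylketene 25 (not isolated)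
Conditions: Me2C=C(Cl)NMe2 (1.2 equiv), CH2Cl2, 0 °C; then syringe-pump addition to Et3N (5 equiv), toluene, 45 °C, final 0.5 mM
Reagents that add atoms: none
Why: Proposed new method: dehydrochlorination of the β,γ-unsaturated acid chloride gives vinylketene 25, whose electrophilic C12 bonds to the central allene carbon C11 while C6 bonds to C7 in an asynchronous, orthogonal [π2s+π2a] cycloaddition across C7=C11; the closest known reaction type is the intramolecular ketene–allene [2+2] cycloaddition that gives 2-methylenecyclobutanones fused to five- and six-membered rings, here extended to a ten-membered ring. The four-membered ring closes by the cycloaddition itself and the ten-membered carbocycle closes in the same event as a macrocyclisation through C6–C7, the untouched C11=C13 bond becoming the exocyclic methylene. The cis C4=C5 bond and the Co2(CO)6 cluster pre-fold the chain so that C6 and C7 are within reach, and the cluster takes C2≡C3 out of conjugation, which blocks the Moore cyclisation of a free (Z)-enyne-ketene (a furanone-conjugated dienylketene would instead undergo 6π electrocyclisation, which is why the furanone is not yet in place). C7 is set by the adjacent C8 stereocentre, the enolate-like C6 being expected to add anti to the C8–O bond (polar Felkin–Anh arrangement within the ring-closing geometry); C6, which is α to the ketone and allylic, can equilibrate under the amine to the trans ring fusion (H6/H7 anti), expected to be the less strained fusion of a four-membered ring on a medium ring, as in trans-fused caryophyllane skeletons. The step needs addition to the proximal rather than the distal allene bond, cycloaddition rather than ketene dimerisation, and no Pauson–Khand reaction of the cluster with the allene; the shorter tether to C7, slow addition at high dilution, and a temperature below that of thermal Pauson–Khand reactions are meant to secure these.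

Step 16
Reactants: 26 hexacarbonyldicobalt complex of cyclobutanone 27
Product: 27 (6R,7R,8S,10R)-2-methylenecyclobutanone (C12=O, C11=C13H2) trans-fused at C6–C7 to cyclodec-4-en-2-yn-1-one (C3 and C6 cis on C4=C5; 4-CH2OAc, 8-O-methacryloyl, 10-Me, 10-OSiEt3)
Conditions: (NH4)2Ce(NO3)6 (5 equiv), acetone, −78 → −30 °C
Reagents that add atoms: none
Why: Oxidative decomplexation by tetravalent cerium at low temperature should release the alkyne while the cyclobutanone, esters and silyl ether survive the short exposure.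

Step 17
Reactants: 27 cyclobutanone (as named in step 16)
Product: 28 (6R,7R,8S,10R)-α-methylene-γ-butyrolactone (6,12-olide) trans-fused at C6–C7 to the same cyclodec-4-en-2-yn-1-one (4-CH2OAc, 8-O-methacryloyl, 10-Me, 10-OSiEt3)
Conditions: mCPBA (1.2 equiv), NaHCO3, CH2Cl2, 0 °C
Reagents that add atoms: 3-chloroperbenzoic acid OOC(=O)c1cccc(Cl)c1
Why: Baeyer–Villiger oxidation of the strained cyclobutanone should outrun epoxidation of the electron-poor alkenes, and the secondary allylic C6 migrates in preference to the vinylic C11 with retention, so oxygen enters between C12 and C6 and the 6R configuration is kept.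

Step 18
Reactants: 28 ynone lactone (as named in step 17)
Product: 30 target CNP0179932.1, via hydroxy ynone 29 (not isolated)
Conditions: HF·pyridine, THF, 0 °C → rt; then Ph3PAuNTf2 (5 mol %), CH2Cl2, rt
Reagents that add atoms: none
Why: Desilylation frees the tertiary C10 hydroxyl, and gold-catalysed 5-endo-dig addition of it to C3 of the ynone (oxa-Michael type cycloisomerisation), helped by release of alkyne strain, should give the 3(2H)-furanone.

**Compound list**
1 | (R)-citramalic acid | C[C@@](O)(CC(=O)O)C(=O)O | starting material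
2 | (R)-2-(2,2,4-trimethyl-5-oxo-1,3-dioxolan-4-yl)acetic acid | C[C@]1(CC(=O)O)OC(C)(C)OC1=O | intermediate
3 | (trimethylsilyl)acetylene | C#C[Si](C)(C)C | starting material
4 | (R)-2-(2,2,4-trimethyl-5-oxo-1,3-dioxolan-4-yl)acetyl chloride | C[C@]1(CC(=O)Cl)OC(C)(C)OC1=O | intermediate
5 | (R)-2,2,5-trimethyl-5-[2-oxo-4-(trimethylsilyl)but-3-yn-1-yl]-1,3-dioxolan-4-one | C[C@]1(CC(=O)C#C[Si](C)(C)C)OC(C)(C)OC1=O | intermediate
6 | (R)-5-[(S)-2-hydroxy-4-(trimethylsilyl)but-3-yn-1-yl]-2,2,5-trimethyl-1,3-dioxolan-4-one | C[C@]1(C[C@H](O)C#C[Si](C)(C)C)OC(C)(C)OC1=O | intermediate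
7 | (3R,5S)-3-hydroxy-3-methyl-5-[(trimethylsilyl)ethynyl]oxolan-2-one | C[C@@]1(O)C[C@@H](C#C[Si](C)(C)C)OC1=O | intermediate
8 | (3R,5S)-5-ethynyl-3-hydroxy-3-methyloxolan-2-one | C[C@@]1(O)C[C@@H](C#C)OC1=O | intermediate
9 | (3R,5S)-3-hydroxy-3-methyl-5-(propa-1,2-dien-1-yl)oxolan-2-one | C[C@@]1(O)C[C@@H](C=C=C)OC1=O | intermediate
10 | (3R,5S)-3-methyl-5-(propa-1,2-dien-1-yl)-3-[(triethylsilyl)oxy]oxolan-2-one | C[C@@]1(O[Si](CC)(CC)CC)C[C@@H](C=C=C)OC1=O | intermediate
11 | ethynylmagnesium bromide | C#C[Mg]Br | starting material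
12 | (4R,6S)-6-hydroxy-4-methyl-4-[(triethylsilyl)oxy]nona-7,8-dien-1-yn-3-one | C#CC(=O)[C@](C)(O[Si](CC)(CC)CC)C[C@H](O)C=C=C | intermediate
13 | prop-2-yn-1-yl acetate | C#CCOC(C)=O | starting material
14 | allyl bromide | C=CCBr | starting material
15 | (Z)-2-bromohexa-2,5-dien-1-yl acetate | CC(=O)OC/C(Br)=C/CC=C | intermediate
16 | (Z)-5-acetoxy-4-bromopent-3-enoic acid | OC(=O)C/C=C(Br)/COC(C)=O | intermediate
17 | tert-butyl (Z)-5-acetoxy-4-bromopent-3-enoate | CC(C)(C)OC(=O)C/C=C(Br)/COC(C)=O | intermediate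
18 | tert-butyl (3E,8R,10S)-4-(acetoxymethyl)-10-hydroxy-8-methyl-7-oxo-8-[(triethylsilyl)oxy]trideca-3,11,12-trien-5-ynoate | CC(C)(C)OC(=O)C/C=C(COC(C)=O)\C#CC(=O)[C@](C)(O[Si](CC)(CC)CC)C[C@H](O)C=C=C | intermediate
19 | methacrylic anhydride | CC(=C)C(=O)OC(=O)C(C)=C | starting material
20 | tert-butyl (3E,8R,10S)-4-(acetoxymethyl)-8-methyl-10-(methacryloyloxy)-7-oxo-8-[(triethylsilyl)oxy]trideca-3,11,12-trien-5-ynoate | CC(C)(C)OC(=O)C/C=C(COC(C)=O)\C#CC(=O)[C@](C)(O[Si](CC)(CC)CC)C[C@H](OC(=O)C(C)=C)C=C=C | intermediate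
21 | hexacarbonyldicobalt complex of ester 20 (cluster on the C2≡C3 alkyne) | CC(C)(C)OC(=O)C/C=C(COC(C)=O)\C12C3(C(=O)[C@](C)(O[Si](CC)(CC)CC)C[C@H](OC(=O)C(C)=C)C=C=C)[Co]1(=C=O)(=C=O)(=C=O)[Co]23(=C=O)(=C=O)=C=O | intermediate
22 | trimethylsilyl ester of complexed seco acid 23 | C[Si](C)(C)OC(=O)C/C=C(COC(C)=O)\C12C3(C(=O)[C@](C)(O[Si](CC)(CC)CC)C[C@H](OC(=O)C(C)=C)C=C=C)[Co]1(=C=O)(=C=O)(=C=O)[Co]23(=C=O)(=C=O)=C=O | intermediate
23 | hexacarbonyldicobalt complex of the seco acid (free acid of 21) | OC(=O)C/C=C(COC(C)=O)\C12C3(C(=O)[C@](C)(O[Si](CC)(CC)CC)C[C@H](OC(=O)C(C)=C)C=C=C)[Co]1(=C=O)(=C=O)(=C=O)[Co]23(=C=O)(=C=O)=C=O | intermediate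
24 | acid chloride of 23 | ClC(=O)C/C=C(COC(C)=O)\C12C3(C(=O)[C@](C)(O[Si](CC)(CC)CC)C[C@H](OC(=O)C(C)=C)C=C=C)[Co]1(=C=O)(=C=O)(=C=O)[Co]23(=C=O)(=C=O)=C=O | intermediate
25 | vinylketene from 24 (ketene C12=C6 conjugated with C4=C5, cluster on C2≡C3) | O=C=C/C=C(COC(C)=O)\C12C3(C(=O)[C@](C)(O[Si](CC)(CC)CC)C[C@H](OC(=O)C(C)=C)C=C=C)[Co]1(=C=O)(=C=O)(=C=O)[Co]23(=C=O)(=C=O)=C=O | intermediate
26 | hexacarbonyldicobalt complex of cyclobutanone 27 | C=C(C)C(=O)O[C@H]1C[C@@](C)(O[Si](CC)(CC)CC)C(=O)C34C5(/C(COC(C)=O)=C\[C@H]2C(=O)C(=C)[C@H]12)[Co]3(=C=O)(=C=O)(=C=O)[Co]45(=C=O)(=C=O)=C=O | intermediate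
27 | (6R,7R,8S,10R)-2-methylenecyclobutanone trans-fused at C6–C7 to cyclodec-4-en-2-yn-1-one (4-CH2OAc, 8-O-methacryloyl, 10-Me, 10-OSiEt3) | C=C(C)C(=O)O[C@H]1C[C@@](C)(O[Si](CC)(CC)CC)C(=O)C#C/C(COC(C)=O)=C\[C@H]2C(=O)C(=C)[C@H]12 | intermediate
28 | (6R,7R,8S,10R)-α-methylene-γ-butyrolactone trans-fused at C6–C7 to the same cyclodec-4-en-2-yn-1-one (10-OSiEt3) | C=C(C)C(=O)O[C@H]1C[C@@](C)(O[Si](CC)(CC)CC)C(=O)C#C/C(COC(C)=O)=C\[C@H]2OC(=O)C(=C)[C@H]12 | intermediate
29 | 10-hydroxy analogue of 28 (free tertiary alcohol, ynone) | C=C(C)C(=O)O[C@H]1C[C@@](C)(O)C(=O)C#C/C(COC(C)=O)=C\[C@H]2OC(=O)C(=C)[C@H]12 | intermediate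
30 | CNP0179932.1 | C=C(C)C(=O)O[C@H]1C[C@@]2(C)OC(=CC2=O)/C(COC(C)=O)=C\[C@H]2OC(=O)C(=C)[C@H]12 | target

**Step count and risks**
Total steps: 18. Longest linear sequence: 15 (steps 1–7 and 11–18).

Most likely to fail:

1. Step 15 (proposed new method). The slow ten-membered closure may be outrun by ketene dimerisation or oligomerisation; the ketene may add across the distal C11=C13 bond; C6 may be delivered to the wrong face of C7; the cluster may engage the allene in a Pauson–Khand reaction. Fallback with known chemistry (chromium-mediated macrocyclic allylation, then carbonylative lactonisation), setting out from 12 and coming back at 28: 4-hydroxybut-2-yn-1-yl acetate is oxidised with MnO2 to 4-oxobut-2-yn-1-yl acetate F1; hydroiodination (NaI, AcOH) gives (Z)-2-iodo-4-oxobut-2-en-1-yl acetate F2; Sonogashira coupling of F2 with 12 gives enynal F3; acylation with 19 gives methacrylate F4; bromine (1 equiv, −78 °C) adds to the allene to give 2-bromoallyl bromide F5; CrCl2 in THF at high dilution closes the ten-membered ring by Nozaki–Hiyama-type allylation of the aldehyde through the substituted allyl terminus (anti, H6/H7 trans) to give bromo alcohol F6; Pd(PPh3)4-catalysed carbonylation (CO, Et3N) lactonises F6 to 28.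

2. Step 16. Decomplexation releases a strained conjugated cycloalkynone, which may be hydrated or oligomerise, and the acidic cerium medium may remove the silyl ether before the product is isolated. Fallback, setting out from 26 and coming back at target 30, inverts the order so that the alkyne is consumed as it is released: HF·pyridine removes the silyl ether on the intact cluster to give hydroxy complex F7; (NH4)2Ce(NO3)6 at −78 °C followed at once by Ph3PAuNTf2 lets the tertiary hydroxyl add transannularly to the freed ynone and gives furanone cyclobutanone F8; mCPBA/NaHCO3 then converts F8 into 30 in the last step.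

3. Step 5. Aminolysis of the lactone or copper-mediated substitution at the propargylic C8–O bond may compete with the Mannich reaction and hydride shift at reflux. Fallback, setting out from 2 and coming back at 9, avoids the terminal alkyne and the copper acetylide: acid chloride 4 (made as in step 2) is coupled (PdCl2(PPh3)2, CuI, Et3N) with methyl prop-2-yn-1-yl carbonate to give ynone carbonate F9; transfer hydrogenation and acid lactonisation as in step 3 give lactone carbonate F10; palladium-catalysed formate hydrogenolysis of the propargylic carbonate (Pd2(dba)3, PBu3, HCO2NH4, THF) through an allenylpalladium hydride gives allene 9.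

Further compounds
F1 | step 15 | 4-oxobut-2-yn-1-yl acetate | CC(=O)OCC#CC=O
F2 | step 15 | (Z)-2-iodo-4-oxobut-2-en-1-yl acetate | CC(=O)OC/C(I)=C/C=O
F3 | step 15 | (2E,7R,9S)-3-(acetoxymethyl)-9-hydroxy-7-methyl-6-oxo-7-[(triethylsilyl)oxy]dodeca-2,10,11-trien-4-ynal | O=C/C=C(COC(C)=O)\C#CC(=O)[C@](C)(O[Si](CC)(CC)CC)C[C@H](O)C=C=C
F4 | step 15 | 9-O-methacryloyl ester of F3 | O=C/C=C(COC(C)=O)\C#CC(=O)[C@](C)(O[Si](CC)(CC)CC)C[C@H](OC(=O)C(C)=C)C=C=C
F5 | step 15 | 2-bromoallyl bromide from F4 (11,12-dibromo-dodeca-2,10-dien-4-ynal; alkene isomers and the 10,11-dibromo regioisomer converge) | O=C/C=C(COC(C)=O)\C#CC(=O)[C@](C)(O[Si](CC)(CC)CC)C[C@H](OC(=O)C(C)=C)C=C(Br)CBr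
F6 | step 15 | (6R,7S,8S,10R)-6-hydroxy-7-(1-bromovinyl)cyclodec-4-en-2-yn-1-one (4-CH2OAc, 8-O-methacryloyl, 10-Me, 10-OSiEt3) | C=C(C)C(=O)O[C@H]1C[C@@](C)(O[Si](CC)(CC)CC)C(=O)C#C/C(COC(C)=O)=C\[C@@H](O)[C@@H]1C(Br)=C
F7 | step 16 | hexacarbonyldicobalt complex of the 10-hydroxy cyclobutanone (desilylated 26) | C=C(C)C(=O)O[C@H]1C[C@@](C)(O)C(=O)C34C5(/C(COC(C)=O)=C\[C@H]2C(=O)C(=C)[C@H]12)[Co]3(=C=O)(=C=O)(=C=O)[Co]45(=C=O)(=C=O)=C=O
F8 | step 16 | furanone cyclobutanone (target skeleton with C12–C6 bond in place of the lactone oxygen) | C=C(C)C(=O)O[C@H]1C[C@@]2(C)OC(=CC2=O)/C(COC(C)=O)=C\[C@H]2C(=O)C(=C)[C@H]12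
F9 | step 5 | (R)-methyl 4-oxo-5-(2,2,4-trimethyl-5-oxo-1,3-dioxolan-4-yl)pent-2-yn-1-yl carbonate | C[C@]1(CC(=O)C#CCOC(=O)OC)OC(C)(C)OC1=O
F10 | step 5 | methyl 3-[(2S,4R)-4-hydroxy-4-methyl-5-oxooxolan-2-yl]prop-2-yn-1-yl carbonate | C[C@@]1(O)C[C@@H](C#CCOC(=O)OC)OC1=O
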